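**Assumption:** the stereodescriptor in the given SMILES corresponds to (2S). The target is therefore treated as (2S)-5,7-dihydroxy-2-[7-(3-methylbut-2-en-1-yl)-1-benzofuran-5-yl]-2,3-dihydro-4H-chromen-4-one (20). Flavanone numbering (O1, C2, C3, C4, C4a, C5–C8, C8a) is used for rings A and C, and benzofuran numbering for ring B.

## The problem

Target 20 is a flavanone: a phloroglucinol-type ring A is fused to the pyranone ring C, and C2 of ring C carries a benzofuran (ring B) bound through its C5 and prenylated at its C7, next to the furan oxygen. The only stereocentre is C2 (S). No other stereocentre can control it, so it must come from a reagent or catalyst and must then survive. C2 is β to the ketone, so any base that enolises C3 opens ring C by E1cB to the chalcone phenoxide and racemises it. C2 is also a benzylic ether carbon para to the furan oxygen, so strong acid can ionise it. The customary closure of ring C makes the O1–C2 bond by oxa-Michael addition, so the stereocentre is created in the one step that is reversible. Ring B is a 1,2,3,5-tetrasubstituted benzene with an unsubstituted furan C2–C3 and a trisubstituted alkene, which rules out hydrogenolysis, strong Lewis acids and hot protic acid for unmasking the two phenols.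

The feature the plan exploits lies in ring A. O1 on C8a and the carbonyl carbon C4 on C4a are neighbours, and C4a is flanked on its other side by the oxygen-bearing C5. This is the pattern a 3-alkoxybenzyne delivers when a nucleophile adds to its distal carbon and an electrophile to its proximal carbon. The chain O1–C2–C3–C4 is then a four-atom unit with an oxygen nucleophile at one end and an acyl-level carbon at the other (a β-hydroxy nitrile), in which C2 already carries its oxygen.

## Retrosynthesis

**20 from 19.** The two O–CH2OCH3 bonds are cut. Methoxymethyl ethers are chosen for ring A because they survive fluoride and organolithium reagents and come off without hydrogen or a strong Lewis acid; benzyl, silyl and methyl ethers each fail one of these tests. The forward step must cleave two acetals without touching the alkene or C2.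

**19 from 8 and 16 (through 17 and 18).** The bonds O1–C8a and C4–C4a are cut, which removes ring A as the aryne 17. The neighbouring cut at O1–C2 (oxa-Michael or displacement at C2) forms a bond at the stereocentre, either reversibly or at an ionisable carbon. The cut at C2–aryl (conjugate arylation of a chromone) asks a catalyst to control a hindered, electron-rich acceptor. The chosen cut touches no bond to C2, halves the molecule, and leaves an acyclic β-hydroxy nitrile 8 and a monocyclic aryne precursor 16. The forward reaction must place oxygen on the correct aryne carbon, let the aryl anion find the nitrile before a proton, and avoid a free ketone under base; the nitrile gives ketimine 18, hydrolysed only on work-up.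

**8 from 7, and 7 from 6.** The C2–H bond is cut (ketone reduction), so the stereocentre is set irreversibly by asymmetric transfer hydrogenation of an aryl ketone before any ring exists. The C2–C3 bond is cut next: a cyanomethyl anion is acylated by ester 6. This two-step entry is preferred to a direct asymmetric cyanomethylation of an aldehyde because its selectivity is better established.

**6 from 5, 5 from 2, 2 from 1.** The benzofuran C7–CH2 bond is cut (prenyl cross-coupling at a bromide). Then the furan ring is cut at C3a–C3 and O1–C2 (alkynylation at an iodide followed by ring closure of the phenol onto the alkyne). Then the C–I bond is cut. Phenol 1 has its oxygen flanked by one bromine and one open position, so the two ortho sites can be used in turn for the furan and for the prenyl group without protecting the phenol.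

**16 from 14 (through 15), 14 from 11 (through 12 and 13), 11 from 10, 10 from 9.** The O–S bond, the C–Si bond, the carbamate and two acetals are cut. The carbamate serves first as the strongest ortho-director and is then exchanged for the triflate. The symmetry of phloroglucinol 9 means that whichever oxygen is left free leads to the same compound 10.

## Roads not taken

**Alternative 1:** the most obvious route. Aldol condensation of the two aromatic halves gives the 2'-hydroxychalcone A1, and ring C is closed by a catalytic asymmetric oxa-Michael addition (O1–C2). The stereocentre is then formed in a reversible step whose microscopic reverse is the racemisation pathway. Plain 2'-hydroxychalcones are weakly activated, so high selectivity normally needs an extra activating ester that must be added and removed. The 6'-alkoxy group also twists the enone. The chosen plan sets C2 by an irreversible ketone reduction and never forms a bond to it again.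

**Alternative 2:** cut C2–aryl. The forward step is a rhodium- or palladium-catalysed asymmetric conjugate addition of boronic acid A3 to chromone A2. The chromone is a vinylogous ester made still less electrophilic by two alkoxy groups. Boronic acid A3 needs a second, differentiated halogen handle on ring B, and electron-rich aryl boronic acids protodeboronate in the aqueous basic medium. The new flavanone is also generated warm and in protic base, where ring C can open. Both halves would be as long as in the chosen plan, but the stereocontrol would rest on an untested catalyst–substrate pair.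

**Alternative 3:** the same two ring-A bonds, but from acrylic acid A4 and aryne 17, by the known annulation of arynes with α,β-unsaturated carboxylic acids. The carboxylate adds to the aryne, the acyl group moves to the ortho carbon, and the phenoxide closes by oxa-Michael addition. C2 is then made last, without control and under hot fluoride, so the product is the racemate A5 and half of it is lost in a resolution. The chosen plan keeps the aryne logic but moves the stereocentre upstream and uses a nitrile so that no enolisable ketone coexists with base.

Key step: step 10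

## Steps

**Step 1**
Reactants: 1 methyl 3-bromo-4-hydroxybenzoate
Product: 2 methyl 3-bromo-4-hydroxy-5-iodobenzoate
Conditions: NIS, TsOH·H2O (cat.), MeCN, rt
Reagents that add atoms: N-iodosuccinimide, O=C1CCC(=O)N1I
Why: Electrophilic aromatic iodination; the phenol directs ortho/para, the para position carries the ester and one ortho position the bromine, so only C5 is open.

**Step 2**
Reactants: 2 methyl 3-bromo-4-hydroxy-5-iodobenzoate
Product: 5 methyl 7-bromo-1-benzofuran-5-carboxylate, via alkynylphenol 3 (not isolated), via 2-silylbenzofuran 4 (not isolated)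
Conditions: ethynyltrimethylsilane, PdCl2(PPh3)2 (cat.), CuI (cat.), Et3N, DMF, rt → 70 °C; then TBAF, THF, rt
Reagents that add atoms: ethynyltrimethylsilane, C#C[Si](C)(C)C
Why: Sonogashira coupling should occur only at C–I because oxidative addition of zerovalent palladium to an aryl iodide is much faster than to an aryl bromide. The ortho-alkynylphenol then closes by copper/base-mediated 5-endo-dig heteroannulation, and fluoride removes the C2 silyl group by protodesilylation.

**Step 3**
Reactants: 5 methyl 7-bromo-1-benzofuran-5-carboxylate
Product: 6 methyl 7-(3-methylbut-2-en-1-yl)-1-benzofuran-5-carboxylate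
Conditions: tributyl(3-methylbut-2-en-1-yl)stannane, Pd(PPh3)4 (cat.), DMF, 100 °C
Reagents that add atoms: tributyl(3-methylbut-2-en-1-yl)stannane, CCCC[Sn](CCCC)(CCCC)CC=C(C)C
Why: Stille cross-coupling; reductive elimination from the aryl(allyl)palladium intermediate at the less hindered allyl terminus should give the linear prenyl arene, and the ester and furan are inert.

**Step 4**
Reactants: 6 methyl 7-(3-methylbut-2-en-1-yl)-1-benzofuran-5-carboxylate
Product: 7 3-[7-(3-methylbut-2-en-1-yl)-1-benzofuran-5-yl]-3-oxopropanenitrile
Conditions: MeCN (2.5 equiv), n-BuLi (2.4 equiv), THF, −78 °C; then 6, −78 → −20 °C; aq. NH4Cl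
Reagents that add atoms: acetonitrile, CC#N
Why: Claisen-type acylation of lithiated acetonitrile; the product is deprotonated by the second equivalent to its stabilised enolate, which stops further addition. Pre-formed LiCH2CN is too weak a base to metalate the benzofuran C2–H.

**Step 5**
Reactants: 7 3-[7-(3-methylbut-2-en-1-yl)-1-benzofuran-5-yl]-3-oxopropanenitrile
Product: 8 (3S)-3-hydroxy-3-[7-(3-methylbut-2-en-1-yl)-1-benzofuran-5-yl]propanenitrile
Conditions: RuCl[(S,S)-TsDPEN](p-cymene) (1 mol %), HCO2H/Et3N (5:2), 30 °C
Reagents that add atoms: none
Why: Noyori–Ikariya asymmetric transfer hydrogenation; the (S,S)-TsDPEN ruthenium hydride should deliver hydrogen to the Re face of the aryl ketone through the CH/π-organised six-membered transition state, as for acetophenone and aroylacetonitriles, giving the (S)-alcohol. The outer-sphere mechanism leaves the prenyl alkene and the furan untouched.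

**Step 6**
Reactants: 9 benzene-1,3,5-triol (phloroglucinol)
Product: 10 3,5-bis(methoxymethoxy)phenol
Conditions: MOMCl (2.0 equiv), i-Pr2NEt, CH2Cl2–DMF, 0 °C → rt
Reagents that add atoms: chloromethyl methyl ether, COCCl
Why: O-alkylation of the phenols with an α-chloro ether; the reaction is statistical, but by symmetry only one bis-ether exists, and it is separated from the mono- and tris-ethers by chromatography.

**Step 7**
Reactants: 10 3,5-bis(methoxymethoxy)phenol
Product: 11 3,5-bis(methoxymethoxy)phenyl N-(propan-2-yl)carbamate
Conditions: i-PrNCO, Et3N (cat.), CH2Cl2, rt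
Reagents that add atoms: isopropyl isocyanate, CC(C)N=C=O
Why: Base-catalysed addition of the phenol to an isocyanate (carbamoylation); it places the strongest ortho-directing group on the one free oxygen.

**Step 8**
Reactants: 11 3,5-bis(methoxymethoxy)phenyl N-(propan-2-yl)carbamate
Product: 14 3,5-bis(methoxymethoxy)-2-(trimethylsilyl)phenyl N-(propan-2-yl)carbamate, via N-silylcarbamate 12 (not isolated), via bis-silylcarbamate 13 (not isolated)
Conditions: TMSOTf, TMEDA, Et2O, rt; then n-BuLi, TMEDA, −78 °C; then TMSCl, −78 °C → rt; aq. NH4Cl
Reagents that add atoms: chlorotrimethylsilane, C[Si](C)(C)Cl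
Why: Directed ortho-metalation; N-silylation in the flask masks the N–H, and the carbamate, acting together with the neighbouring methoxymethoxy group, should steer lithiation to C2, where the silyl chloride is captured. The N-silyl group is lost on aqueous work-up.

**Step 9**
Reactants: 14 3,5-bis(methoxymethoxy)-2-(trimethylsilyl)phenyl N-(propan-2-yl)carbamate
Product: 16 3,5-bis(methoxymethoxy)-2-(trimethylsilyl)phenyl trifluoromethanesulfonate, via silylphenol 15 (not isolated)
Conditions: DBU, Et2NH, MeCN, 40 °C; then PhNTf2, rt
Reagents that add atoms: N-phenylbis(trifluoromethanesulfonimide), O=S(=O)(N(c1ccccc1)S(=O)(=O)C(F)(F)F)C(F)(F)F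
Why: E1cB cleavage of the N–H carbamate by DBU (the isocyanate is trapped by diethylamine as a urea) frees the phenoxide, which is sulfonylated in the same flask; this is the standard entry to ortho-silylaryl triflates as fluoride-triggered aryne precursors.

**Step 10**
Reactants: 8 (3S)-3-hydroxy-3-[7-(3-methylbut-2-en-1-yl)-1-benzofuran-5-yl]propanenitrile; 16 3,5-bis(methoxymethoxy)-2-(trimethylsilyl)phenyl trifluoromethanesulfonate
Product: 19 (2S)-5,7-bis(methoxymethoxy)-2-[7-(3-methylbut-2-en-1-yl)-1-benzofuran-5-yl]-2,3-dihydro-4H-chromen-4-one, via aryne 17 (not isolated), via ketimine 18 (not isolated)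
Conditions: 16 (1.4 equiv), CsF (4 equiv), 18-crown-6, THF, −20 → 20 °C; then AcOH/NaOAc buffer (pH 4.5), THF–H2O, rt
Reagents that add atoms: water, O
Why: Proposed new method: a formal [4+2] annulation of an aryne with an aliphatic β-hydroxy nitrile, in which fluoride desilylates 16 and triflate leaves to give aryne 17, the fluoride-bound alkoxide of 8 adds through oxygen, the resulting aryl anion adds to the nitrile carbon to give the N-anion of ketimine 18, which is protonated on nitrogen, and the buffered work-up hydrolyses C=NH to C=O. The closest known reaction types are the annulation of arynes with salicylates to xanthones and with α,β-unsaturated carboxylic acids to 4-chromanones (O-arylation, then capture of the aryl anion by the acyl carbon), the O–H insertion of aliphatic alcohols into arynes, and the Parham-type cyclisation of aryl anions onto a tethered nitrile. Ring C is closed as a six-membered ring by 6-exo-dig attack of the C4a anion on C4, after the intermolecular formation of O1–C8a. No new stereocentre is formed: C2 is the carbinol carbon of 8 and none of its four bonds is made or broken, so the (S) configuration is carried over with retention. The regioselectivity on the aryne is secured by its C3 methoxymethoxy group, whose inductive effect distorts the triple bond so that the nucleophile enters at the distal carbon (future C8a) and the charge develops at the proximal carbon (future C4a) next to the C–O bond; this places C4 between O1 and the C5 oxygen as in ring A, and the second ether is too remote to compete. Cyclisation must outrun protonation of the aryl anion: the medium is aprotic, excess fluoride holds the only acidic proton as bifluoride, and the nitrile sits in reach through a six-membered transition state. O-arylation should be chemoselective because fluoride does not deprotonate the α-CH2 of the nitrile and because the furan and prenyl π-systems react with arynes far more slowly than an alkoxide. A nitrile is chosen as the acyl equivalent so that the ring-C ketone, whose enolate would open ring C by E1cB and racemise C2, does not exist while base is present; the imine C3–H is far less acidic and the ketone is released only at pH 4–5.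

**Step 11**
Reactants: 19 (2S)-5,7-bis(methoxymethoxy)-2-[7-(3-methylbut-2-en-1-yl)-1-benzofuran-5-yl]-2,3-dihydro-4H-chromen-4-one
Product: 20 (2S)-5,7-dihydroxy-2-[7-(3-methylbut-2-en-1-yl)-1-benzofuran-5-yl]-2,3-dihydro-4H-chromen-4-one
Conditions: HCl (3 M in MeOH), 0 → 40 °C
Reagents that add atoms: none
Why: Acid-catalysed acetal exchange cleaves both methoxymethyl ethers, with methanol carrying off the fragments as dimethoxymethane. The O1–C2 bond is deactivated towards ionisation by conjugation of O1 with the C4 carbonyl, and the prenyl group has no free ortho-phenol to cyclise onto, so C2 and the alkene should survive.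

## Compound list

1 | methyl 3-bromo-4-hydroxybenzoate | COC(=O)c1ccc(O)c(Br)c1 | starting material
2 | methyl 3-bromo-4-hydroxy-5-iodobenzoate | COC(=O)c1cc(Br)c(O)c(I)c1 | intermediate
3 | methyl 3-bromo-4-hydroxy-5-[(trimethylsilyl)ethynyl]benzoate | COC(=O)c1cc(Br)c(O)c(C#C[Si](C)(C)C)c1 | intermediate
4 | methyl 7-bromo-2-(trimethylsilyl)-1-benzofuran-5-carboxylate | COC(=O)c1cc(Br)c2oc([Si](C)(C)C)cc2c1 | intermediate
5 | methyl 7-bromo-1-benzofuran-5-carboxylate | COC(=O)c1cc(Br)c2occc2c1 | intermediate
6 | methyl 7-(3-methylbut-2-en-1-yl)-1-benzofuran-5-carboxylate | COC(=O)c1cc(CC=C(C)C)c2occc2c1 | intermediate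
7 | 3-[7-(3-methylbut-2-en-1-yl)-1-benzofuran-5-yl]-3-oxopropanenitrile | CC(C)=CCc1cc(C(=O)CC#N)cc2ccoc12 | intermediate
8 | (3S)-3-hydroxy-3-[7-(3-methylbut-2-en-1-yl)-1-benzofuran-5-yl]propanenitrile | CC(C)=CCc1cc([C@@H](O)CC#N)cc2ccoc12 | intermediate
9 | benzene-1,3,5-triol (phloroglucinol) | Oc1cc(O)cc(O)c1 | starting material
10 | 3,5-bis(methoxymethoxy)phenol | COCOc1cc(O)cc(OCOC)c1 | intermediate
11 | 3,5-bis(methoxymethoxy)phenyl N-(propan-2-yl)carbamate | CC(C)NC(=O)Oc1cc(OCOC)cc(OCOC)c1 | intermediate
12 | 3,5-bis(methoxymethoxy)phenyl N-(propan-2-yl)-N-(trimethylsilyl)carbamate | CC(C)N(C(=O)Oc1cc(OCOC)cc(OCOC)c1)[Si](C)(C)C | intermediate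
13 | 3,5-bis(methoxymethoxy)-2-(trimethylsilyl)phenyl N-(propan-2-yl)-N-(trimethylsilyl)carbamate | CC(C)N(C(=O)Oc1cc(OCOC)cc(OCOC)c1[Si](C)(C)C)[Si](C)(C)C | intermediate
14 | 3,5-bis(methoxymethoxy)-2-(trimethylsilyl)phenyl N-(propan-2-yl)carbamate | CC(C)NC(=O)Oc1cc(OCOC)cc(OCOC)c1[Si](C)(C)C | intermediate
15 | 3,5-bis(methoxymethoxy)-2-(trimethylsilyl)phenol | COCOc1cc(O)c([Si](C)(C)C)c(OCOC)c1 | intermediate
16 | 3,5-bis(methoxymethoxy)-2-(trimethylsilyl)phenyl trifluoromethanesulfonate | COCOc1cc(OCOC)c([Si](C)(C)C)c(OS(=O)(=O)C(F)(F)F)c1 | intermediate
17 | 3,5-bis(methoxymethoxy)benzyne (1,2-didehydro-3,5-bis(methoxymethoxy)benzene) | COCOC1=CC(OCOC)=CC#C1 | intermediate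
18 | (2S)-5,7-bis(methoxymethoxy)-2-[7-(3-methylbut-2-en-1-yl)-1-benzofuran-5-yl]-2,3-dihydro-4H-chromen-4-imine | CC(C)=CCc1cc([C@@H]2CC(=N)c3c(OCOC)cc(OCOC)cc3O2)cc2ccoc12 | intermediate
19 | (2S)-5,7-bis(methoxymethoxy)-2-[7-(3-methylbut-2-en-1-yl)-1-benzofuran-5-yl]-2,3-dihydro-4H-chromen-4-one | CC(C)=CCc1cc([C@@H]2CC(=O)c3c(OCOC)cc(OCOC)cc3O2)cc2ccoc12 | intermediate
20 | (2S)-5,7-dihydroxy-2-[7-(3-methylbut-2-en-1-yl)-1-benzofuran-5-yl]-2,3-dihydro-4H-chromen-4-one | CC(C)=CCc1cc([C@@H]2CC(=O)c3c(O)cc(O)cc3O2)cc2ccoc12 | target

## Step count and risks

Total step count: 11. Longest linear sequence: 7 steps (steps 1–5, 10 and 11); the aryne-precursor arm has 4 steps (steps 6–9).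

**Step 10 (key step, proposed new method).** The most likely failure is protonation of the aryl anion before it reaches the nitrile, which would stop at simple O–H insertion; aliphatic alcohols are less acidic than the phenols for which this annulation type is established. Further risks are loss of configuration through retro-addition of the alkoxide of 8, β-elimination of the new aryloxide after α-deprotonation, and an ene reaction of the aryne with the prenyl group. The fallback uses known chemistry and sets out from 6:
- Reduction (LiAlH4) would give [7-(3-methylbut-2-en-1-yl)-1-benzofuran-5-yl]methanol F1.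
- Oxidation (MnO2) would give 7-(3-methylbut-2-en-1-yl)-1-benzofuran-5-carbaldehyde F2.
- Claisen–Schmidt condensation with commercially available 2'-hydroxy-4',6'-bis(methoxymethoxy)acetophenone (KOH, EtOH) would give (2E)-1-[2-hydroxy-4,6-bis(methoxymethoxy)phenyl]-3-[7-(3-methylbut-2-en-1-yl)-1-benzofuran-5-yl]prop-2-en-1-one F3.
- NaOAc in hot ethanol would close it to racemic 5,7-bis(methoxymethoxy)-2-[7-(3-methylbut-2-en-1-yl)-1-benzofuran-5-yl]-2,3-dihydro-4H-chromen-4-one F4.
- Kinetic resolution by rhodium-catalysed asymmetric transfer hydrogenation (Cp*RhCl[TsDPEN], HCO2H/Et3N), with the catalyst enantiomer that reduces the (2R)-ketone faster, should leave the (2S)-ketone and convert the other half into (2R,4R)-5,7-bis(methoxymethoxy)-2-[7-(3-methylbut-2-en-1-yl)-1-benzofuran-5-yl]-3,4-dihydro-2H-chromen-4-ol F5, removed by chromatography.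

The fallback comes back to the route at 19.

**Step 8.** Lithiation may occur at C4 between the two methoxymethoxy groups instead of next to the carbamate, and the acetals may be attacked by the silyl triflate during N-silylation. The fallback sets out from 10 and places the ortho substituent by an electrophilic mechanism:
- Ortho-selective bromination (NBS, catalytic i-Pr2NH, CH2Cl2, low temperature) would give 2-bromo-3,5-bis(methoxymethoxy)phenol F6.
- Silylation with hexamethyldisilazane would give [2-bromo-3,5-bis(methoxymethoxy)phenoxy]trimethylsilane F7.
- Bromine–lithium exchange with n-BuLi, then 1,3-migration of silicon from oxygen to carbon (retro-Brook rearrangement) and trapping of the lithium phenoxide with Tf2O, would complete the sequence.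

The fallback comes back to the route at 16.

**Step 3.** The prenyl group may be transferred with allylic transposition (branched isomer), or the bromide may be reduced. The fallback sets out from 5:
- Suzuki–Miyaura coupling with allylboronic acid pinacol ester (PdCl2(dppf), K3PO4) would give methyl 7-(prop-2-en-1-yl)-1-benzofuran-5-carboxylate F8, where the two allyl termini are identical.
- Cross-metathesis with 2-methylbut-2-ene (second-generation Grubbs catalyst) would then build the prenyl group.

The fallback comes back to the route at 6.

**Step 11.** Acid may add methanol or HCl across the trisubstituted alkene, or ionise C2, during acetal cleavage. The fallback postpones the alkene until after the acid step and sets out from 5: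
- Acylation of LiCH2CN would give 3-(7-bromo-1-benzofuran-5-yl)-3-oxopropanenitrile F9.
- Transfer hydrogenation as in step 5 would give (3S)-3-(7-bromo-1-benzofuran-5-yl)-3-hydroxypropanenitrile F10.
- Annulation with 16 as in step 10 would give (2S)-2-(7-bromo-1-benzofuran-5-yl)-5,7-bis(methoxymethoxy)-2,3-dihydro-4H-chromen-4-one F11.
- HCl in methanol would give (2S)-2-(7-bromo-1-benzofuran-5-yl)-5,7-dihydroxy-2,3-dihydro-4H-chromen-4-one F12.
- A final Stille coupling with the prenylstannane under mild conditions (Pd(P(t-Bu)3)2, 50 °C) would install the prenyl group.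

The fallback comes back to the route at 20.

## Further compounds

F1 | step 10 | [7-(3-methylbut-2-en-1-yl)-1-benzofuran-5-yl]methanol | CC(C)=CCc1cc(CO)cc2ccoc12
F2 | step 10 | 7-(3-methylbut-2-en-1-yl)-1-benzofuran-5-carbaldehyde | CC(C)=CCc1cc(C=O)cc2ccoc12
F3 | step 10 | (2E)-1-[2-hydroxy-4,6-bis(methoxymethoxy)phenyl]-3-[7-(3-methylbut-2-en-1-yl)-1-benzofuran-5-yl]prop-2-en-1-one | CC(C)=CCc1cc(/C=C/C(=O)c3c(O)cc(OCOC)cc3OCOC)cc2ccoc12
F4 | step 10 | racemic 5,7-bis(methoxymethoxy)-2-[7-(3-methylbut-2-en-1-yl)-1-benzofuran-5-yl]-2,3-dihydro-4H-chromen-4-one | CC(C)=CCc1cc(C2CC(=O)c3c(OCOC)cc(OCOC)cc3O2)cc2ccoc12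
F5 | step 10 | (2R,4R)-5,7-bis(methoxymethoxy)-2-[7-(3-methylbut-2-en-1-yl)-1-benzofuran-5-yl]-3,4-dihydro-2H-chromen-4-ol | CC(C)=CCc1cc([C@H]2C[C@@H](O)c3c(OCOC)cc(OCOC)cc3O2)cc2ccoc12
F6 | step 8 | 2-bromo-3,5-bis(methoxymethoxy)phenol | COCOc1cc(O)c(Br)c(OCOC)c1
F7 | step 8 | [2-bromo-3,5-bis(methoxymethoxy)phenoxy]trimethylsilane | COCOc1cc(O[Si](C)(C)C)c(Br)c(OCOC)c1
F8 | step 3 | methyl 7-(prop-2-en-1-yl)-1-benzofuran-5-carboxylate | COC(=O)c1cc(CC=C)c2occc2c1
F9 | step 11 | 3-(7-bromo-1-benzofuran-5-yl)-3-oxopropanenitrile | N#CCC(=O)c1cc(Br)c2occc2c1
F10 | step 11 | (3S)-3-(7-bromo-1-benzofuran-5-yl)-3-hydroxypropanenitrile | Brc1cc([C@@H](O)CC#N)cc2ccoc12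
F11 | step 11 | (2S)-2-(7-bromo-1-benzofuran-5-yl)-5,7-bis(methoxymethoxy)-2,3-dihydro-4H-chromen-4-one | Brc1cc([C@@H]2CC(=O)c3c(OCOC)cc(OCOC)cc3O2)cc2ccoc12
F12 | step 11 | (2S)-2-(7-bromo-1-benzofuran-5-yl)-5,7-dihydroxy-2,3-dihydro-4H-chromen-4-one | Brc1cc([C@@H]2CC(=O)c3c(O)cc(O)cc3O2)cc2ccoc12
A1 | alternative 1 | (2E)-1-[2-hydroxy-4,6-bis(methoxymethoxy)phenyl]-3-[7-(3-methylbut-2-en-1-yl)-1-benzofuran-5-yl]prop-2-en-1-one | CC(C)=CCc1cc(/C=C/C(=O)c3c(O)cc(OCOC)cc3OCOC)cc2ccoc12
A2 | alternative 2 | 5,7-bis(methoxymethoxy)-4H-chromen-4-one | O=c1ccoc2cc(OCOC)cc(OCOC)c12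
A3 | alternative 2 | [7-(3-methylbut-2-en-1-yl)-1-benzofuran-5-yl]boronic acid | CC(C)=CCc1cc(B(O)O)cc2ccoc12
A4 | alternative 3 | (2E)-3-[7-(3-methylbut-2-en-1-yl)-1-benzofuran-5-yl]prop-2-enoic acid | CC(C)=CCc1cc(/C=C/C(=O)O)cc2ccoc12
A5 | alternative 3 | racemic 5,7-bis(methoxymethoxy)-2-[7-(3-methylbut-2-en-1-yl)-1-benzofuran-5-yl]-2,3-dihydro-4H-chromen-4-one | CC(C)=CCc1cc(C2CC(=O)c3c(OCOC)cc(OCOC)cc3O2)cc2ccoc12
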